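The route is built on forming the bond between C2 of the hexahydrobenzofuran ring and the first carbon of the polyene chain. C2 is at once allylic to C3=C3a and α to the ring oxygen O1, so a 2-ethoxy acetal, used as an anomeric mixture, ionises to a single planar furanylium ion. In one operation a complete C19 heptaenyl boronate transfers its methyl-bearing alkenyl carbon to this cation under a chiral hydroxy-acid catalyst, which joins both halves and sets the last stereocentre stereoconvergently. The precursors are a 6R p-nitrobenzoate acetal, made from (4R,6R)-actinol through the loliolide skeleton with a late Mitsunobu inversion, and a polyenylboronic acid built from the C10-dialdehyde.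

Key step: step 13

Remark: the catalyst of step 13 is written as its (2R,3R) enantiomer and stands for whichever enantiomer delivers the alkenyl group to the Si face of C2 (both come from the tartaric acids); compounds 1, 11, 13 and 17 are taken as catalogue compounds.

**Step 1**
Reactants: 1 (4R,6R)-4-hydroxy-2,2,6-trimethylcyclohexan-1-one (actinol)
Product: 2 (1R,5R)-3,3,5-trimethyl-4-oxocyclohexyl acetate
Conditions: Ac2O, pyridine, DMAP (cat.), CH2Cl2, 0 °C → rt
Reagents that add atoms: acetic anhydride, CC(=O)OC(C)=O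
Why: DMAP-catalysed acylation of the secondary alcohol touches no stereocentre and keeps this hydroxyl out of steps 2–4.

**Step 2**
Reactants: 2 (1R,5R)-3,3,5-trimethyl-4-oxocyclohexyl acetate
Product: 3 (1R)-3,5,5-trimethyl-4-[(trimethylsilyl)oxy]cyclohex-3-en-1-yl acetate
Conditions: TMSOTf, Et3N, CH2Cl2, 0 °C → rt
Reagents that add atoms: trimethylsilyl trifluoromethanesulfonate, C[Si](C)(C)OS(=O)(=O)C(F)(F)F
Why: Soft enolisation and O-silylation of a ketone with a single α-hydrogen can give only the tetrasubstituted silyl enol ether; the methyl-bearing stereocentre is erased on purpose and the ester is not enolised.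

**Step 3**
Reactants: 3 (1R)-3,5,5-trimethyl-4-[(trimethylsilyl)oxy]cyclohex-3-en-1-yl acetate
Product: 5 (1S,3R)-3-hydroxy-3,5,5-trimethyl-4-oxocyclohexyl acetate, via α-silyloxy ketone 4 (not isolated)
Conditions: mCPBA, NaHCO3, CH2Cl2, −20 → 0 °C; then 1 M HCl, THF, rt
Reagents that add atoms: 3-chloroperbenzoic acid, OOC(=O)c1cccc(Cl)c1
Why: Rubottom oxidation (epoxidation of the silyl enol ether, ring opening with 1,4-silyl shift, desilylation); the peracid should attack axially on the half-chair face anti to the acetoxy group, as is usual for 3-acyloxy-β-ionone-type rings, so the new tertiary hydroxyl (3R) is set trans to the acetate.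

**Step 4**
Reactants: 5 (1S,3R)-3-hydroxy-3,5,5-trimethyl-4-oxocyclohexyl acetate
Product: 7 (6S,7aR)-4,4,7a-trimethyl-2-oxo-2,4,5,6,7,7a-hexahydro-1-benzofuran-6-yl acetate (loliolide acetate), via acyl ylide 6 (not isolated)
Conditions: Ph3P=C=C=O, toluene, reflux
Reagents that add atoms: (triphenylphosphoranylidene)ketene, O=C=C=P(c1ccccc1)(c1ccccc1)c1ccccc1
Why: The tertiary alcohol adds to the ketene ylide and the resulting stabilised ylide ester closes onto the neighbouring hindered ketone by intramolecular Wittig olefination to give the butenolide; no stereocentre is affected.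

**Step 5**
Reactants: 7 (6S,7aR)-4,4,7a-trimethyl-2-oxo-2,4,5,6,7,7a-hexahydro-1-benzofuran-6-yl acetate
Product: 8 (2RS,6S,7aR)-4,4,7a-trimethyl-2,4,5,6,7,7a-hexahydro-1-benzofuran-2,6-diol (anomeric mixture)
Conditions: DIBAL-H (3 equiv), CH2Cl2, −78 °C; MeOH, then Rochelle salt
Reagents that add atoms: none
Why: Partial hydride reduction of the butenolide stops at the aluminium hemiacetal at −78 °C and the same reagent removes the acetate; the lactol cannot aromatise to a furan because C7a is quaternary.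

**Step 6**
Reactants: 8 (2RS,6S,7aR)-4,4,7a-trimethyl-2,4,5,6,7,7a-hexahydro-1-benzofuran-2,6-diol
Product: 9 (2RS,6S,7aR)-2-ethoxy-4,4,7a-trimethyl-2,4,5,6,7,7a-hexahydro-1-benzofuran-6-ol
Conditions: EtOH, PPTS (cat.), 3 Å MS, rt
Reagents that add atoms: ethanol, CCO
Why: Acid-catalysed acetalisation through the allylic oxocarbenium ion converts only the hemiacetal hydroxyl; the axial secondary alcohol is untouched and the anomeric configuration is irrelevant for step 13.

**Step 7**
Reactants: 9 (2RS,6S,7aR)-2-ethoxy-4,4,7a-trimethyl-2,4,5,6,7,7a-hexahydro-1-benzofuran-6-ol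
Product: 10 (2RS,6R,7aR)-2-ethoxy-4,4,7a-trimethyl-2,4,5,6,7,7a-hexahydro-1-benzofuran-6-yl 4-nitrobenzoate
Conditions: 4-nitrobenzoic acid, PPh3, DIAD, toluene, 0 °C → rt
Reagents that add atoms: 4-nitrobenzoic acid, OC(=O)c1ccc(cc1)[N+](=O)[O-]
Why: Mitsunobu esterification with SN2 inversion turns the axial 6S alcohol (syn-axial to two methyl groups) into the equatorial 6R ester, the carboxylate entering along the open equatorial trajectory; this sets the C6 configuration of the target and protects the oxygen.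

**Step 8**
Reactants: 11 ethyl (2E)-4-bromo-2-methylbut-2-enoate
Product: 12 ethyl (2E)-4-(diethoxyphosphoryl)-2-methylbut-2-enoate
Conditions: P(OEt)3, neat, 120 °C, EtBr distilled off
Reagents that add atoms: triethyl phosphite, CCOP(OCC)OCC
Why: Michaelis–Arbuzov reaction of a primary allylic bromide; the E geometry of the enoate is kept.

**Step 9**
Reactants: 12 ethyl (2E)-4-(diethoxyphosphoryl)-2-methylbut-2-enoate; 13 (2E,4E,6E)-2,7-dimethylocta-2,4,6-trienedial
Product: 14 ethyl (2E,4E,6E,8E,10E)-2,6,11-trimethyl-12-oxododeca-2,4,6,8,10-pentaenoate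
Conditions: NaH, THF, 0 °C; anion added slowly to 13 (3 equiv), −20 °C → rt
Reagents that add atoms: none
Why: Horner–Wadsworth–Emmons olefination with a stabilised allylic phosphonate is E-selective, and the excess of dialdehyde (recoverable) limits the reaction to one formyl group.

**Step 10**
Reactants: 14 ethyl (2E,4E,6E,8E,10E)-2,6,11-trimethyl-12-oxododeca-2,4,6,8,10-pentaenoate
Product: 16 ethyl (2E,4E,6E,8E,10E,12E)-2,6,11-trimethyl-14-oxotetradeca-2,4,6,8,10,12-hexaenoate, via dioxolane 15 (not isolated)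
Conditions: (1,3-dioxolan-2-ylmethyl)triphenylphosphonium bromide, KOtBu, THF, 0 °C → rt; then 1 M HCl, THF, rt, dark
Reagents that add atoms: (1,3-dioxolan-2-ylmethyl)triphenylphosphonium bromide, [Br-].C1COC(C[P+](c2ccccc2)(c2ccccc2)c2ccccc2)O1; water, O
Why: Wittig two-carbon homologation with a masked formylmethylene ylide avoids the over-homologation of free formyl ylides, and the acidic acetal hydrolysis should also equilibrate the new double bond to the E enal.

**Step 11**
Reactants: 16 ethyl (2E,4E,6E,8E,10E,12E)-2,6,11-trimethyl-14-oxotetradeca-2,4,6,8,10,12-hexaenoate; 17 1,1-bis(4,4,5,5-tetramethyl-1,3,2-dioxaborolan-2-yl)ethane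
Product: 18 ethyl (2E,4E,6E,8E,10E,12E,14Z)-2,6,11-trimethyl-15-(4,4,5,5-tetramethyl-1,3,2-dioxaborolan-2-yl)hexadeca-2,4,6,8,10,12,14-heptaenoate
Conditions: 17, LiTMP (from TMPH and n-BuLi), THF, 0 °C; then 16, −78 °C → rt
Reagents that add atoms: none
Why: Boron–Wittig olefination: the α-boryl carbanion adds 1,2 to the aldehyde and syn B–O elimination gives the trisubstituted alkenyl boronate with the polyene chain anti to the bulky remaining boronate, so chain and methyl are cis (14Z), the geometry needed for the 9E bond of the carotenoid.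

**Step 12**
Reactants: 18 ethyl (2E,4E,6E,8E,10E,12E,14Z)-2,6,11-trimethyl-15-(4,4,5,5-tetramethyl-1,3,2-dioxaborolan-2-yl)hexadeca-2,4,6,8,10,12,14-heptaenoate
Product: 19 [(2Z,4E,6E,8E,10E,12E,14E)-16-ethoxy-6,11,15-trimethyl-16-oxohexadeca-2,4,6,8,10,12,14-heptaen-2-yl]boronic acid
Conditions: NaIO4, NH4OAc, acetone/H2O, rt, dark
Reagents that add atoms: water, O
Why: Oxidative cleavage of the released pinacol by periodate drives hydrolysis of the boronic ester under near-neutral conditions that leave polyene and ester alone; the sensitive polyenylboronic acid is used at once.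

**Step 13**
Reactants: 10 (2RS,6R,7aR)-2-ethoxy-4,4,7a-trimethyl-2,4,5,6,7,7a-hexahydro-1-benzofuran-6-yl 4-nitrobenzoate; 19 [(2Z,4E,6E,8E,10E,12E,14E)-16-ethoxy-6,11,15-trimethyl-16-oxohexadeca-2,4,6,8,10,12,14-heptaen-2-yl]boronic acid
Product: 21 ethyl (2E,4E,6E,8E,10E,12E,14E)-2,6,11-trimethyl-15-[(2R,6R,7aR)-4,4,7a-trimethyl-6-[(4-nitrobenzoyl)oxy]-2,4,5,6,7,7a-hexahydro-1-benzofuran-2-yl]hexadeca-2,4,6,8,10,12,14-heptaenoate, via diethyl boronate 20 (not isolated)
Conditions: 19, EtOH, 3 Å MS, EtOAc, rt; then 10, (2R,3R)-4-(dibenzylamino)-2,3-dihydroxy-4-oxobutanoic acid (20 mol%), Yb(OTf)3 (10 mol%), −40 → 0 °C, dark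
Reagents that add atoms: none
Why: Proposed new method: ytterbium triflate ionises both anomers of 10 at C2, which is allylic to C3=C3a and α to O1, to one planar 2H-furanylium ion, while the tartaric acid amide exchanges onto 20 to give a more Lewis-acidic chiral acyloxy-dioxaborolane that takes up the ethoxide and, inside the resulting borate–oxocarbenium ion pair, transfers its boron-bound alkenyl carbon to C2 with retention of the alkene geometry. The closest known reaction type is the chiral hydroxy-acid/lanthanide-triflate-catalysed addition of alkenyl boronates to pyrylium ions generated from 2-alkoxy-2H-chromenes, and in racemic form the BF3-promoted coupling of alkenyltrifluoroborates with cyclic acetals; it is new here for a non-benzannulated dihydrofuranyl acetal and a polyenyl boronate. No ring is closed. The one new stereocentre (C2, 2R) is under catalyst control: around C2 the cation is almost locally mirror-symmetric (7a-methyl on one face, the C7 methylene on the other), so the substrate should give little bias and the chiral borate decides, delivery to the Si face (anti to the 7a-methyl) giving 2R, and because both anomers pass through the same cation the step is stereoconvergent. The step needs C2-over-C3a regioselectivity, secured by the fully substituted neopentyl C3a, and ipso transfer of the boron-bearing carbon instead of vinylogous attack along the polyene, secured by the intramolecular transfer from the borate. The acceptor-terminated polyene, the ethyl ester and the p-nitrobenzoate should be inert to the weakly acidic medium at low temperature.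

**Step 14**
Reactants: 21 ethyl (2E,4E,6E,8E,10E,12E,14E)-2,6,11-trimethyl-15-[(2R,6R,7aR)-4,4,7a-trimethyl-6-[(4-nitrobenzoyl)oxy]-2,4,5,6,7,7a-hexahydro-1-benzofuran-2-yl]hexadeca-2,4,6,8,10,12,14-heptaenoate
Product: 22 (2R,6R,7aR)-2-[(2E,4E,6E,8E,10E,12E,14E)-16-hydroxy-6,11,15-trimethylhexadeca-2,4,6,8,10,12,14-heptaen-2-yl]-4,4,7a-trimethyl-2,4,5,6,7,7a-hexahydro-1-benzofuran-6-ol
Conditions: DIBAL-H (6 equiv), CH2Cl2, −78 → −20 °C; Rochelle salt
Reagents that add atoms: none
Why: DIBAL reduces the conjugated ethyl ester 1,2 to the allylic alcohol and cleaves the p-nitrobenzoate reductively in the same operation; polyene, cyclic allylic ether and all stereocentres should be untouched.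

**Step 15**
Reactants: 22 (2R,6R,7aR)-2-[(2E,4E,6E,8E,10E,12E,14E)-16-hydroxy-6,11,15-trimethylhexadeca-2,4,6,8,10,12,14-heptaen-2-yl]-4,4,7a-trimethyl-2,4,5,6,7,7a-hexahydro-1-benzofuran-6-ol
Product: 23 (2E,4E,6E,8E,10E,12E,14E)-15-[(2R,6R,7aR)-6-hydroxy-4,4,7a-trimethyl-2,4,5,6,7,7a-hexahydro-1-benzofuran-2-yl]-2,6,11-trimethylhexadeca-2,4,6,8,10,12,14-heptaenal (target)
Conditions: MnO2 (activated, excess), CH2Cl2, rt, dark
Reagents that add atoms: none
Why: Activated manganese dioxide oxidises only the allylic (polyenylic) primary alcohol to the conjugated aldehyde and leaves the saturated secondary hydroxyl at C6.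

**Compound list**

1 | (4R,6R)-4-hydroxy-2,2,6-trimethylcyclohexan-1-one | O=C1C(C)(C)C[C@H](O)C[C@H]1C | starting material
2 | (1R,5R)-3,3,5-trimethyl-4-oxocyclohexyl acetate | O=C1C(C)(C)C[C@H](OC(C)=O)C[C@H]1C | intermediate
3 | (1R)-3,5,5-trimethyl-4-[(trimethylsilyl)oxy]cyclohex-3-en-1-yl acetate | C[Si](C)(C)OC1=C(C)C[C@@H](OC(C)=O)CC1(C)C | intermediate
4 | (1S,3R)-3,5,5-trimethyl-4-oxo-3-[(trimethylsilyl)oxy]cyclohexyl acetate | O=C1C(C)(C)C[C@H](OC(C)=O)C[C@@]1(C)O[Si](C)(C)C | intermediate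
5 | (1S,3R)-3-hydroxy-3,5,5-trimethyl-4-oxocyclohexyl acetate | O=C1C(C)(C)C[C@H](OC(C)=O)C[C@@]1(C)O | intermediate
6 | (1R,5S)-5-(acetyloxy)-1,3,3-trimethyl-2-oxocyclohexyl (triphenyl-λ5-phosphanylidene)acetate | O=C1C(C)(C)C[C@H](OC(C)=O)C[C@@]1(C)OC(=O)C=P(c1ccccc1)(c1ccccc1)c1ccccc1 | intermediate
7 | (6S,7aR)-4,4,7a-trimethyl-2-oxo-2,4,5,6,7,7a-hexahydro-1-benzofuran-6-yl acetate | O=C1C=C2C(C)(C)C[C@H](OC(C)=O)C[C@@]2(C)O1 | intermediate
8 | (2RS,6S,7aR)-4,4,7a-trimethyl-2,4,5,6,7,7a-hexahydro-1-benzofuran-2,6-diol | OC1C=C2C(C)(C)C[C@H](O)C[C@@]2(C)O1 | intermediate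
9 | (2RS,6S,7aR)-2-ethoxy-4,4,7a-trimethyl-2,4,5,6,7,7a-hexahydro-1-benzofuran-6-ol | CCOC1C=C2C(C)(C)C[C@H](O)C[C@@]2(C)O1 | intermediate
10 | (2RS,6R,7aR)-2-ethoxy-4,4,7a-trimethyl-2,4,5,6,7,7a-hexahydro-1-benzofuran-6-yl 4-nitrobenzoate | CCOC1C=C2C(C)(C)C[C@@H](OC(=O)c3ccc(cc3)[N+](=O)[O-])C[C@@]2(C)O1 | intermediate
11 | ethyl (2E)-4-bromo-2-methylbut-2-enoate | CCOC(=O)/C(C)=C/CBr | starting material
12 | ethyl (2E)-4-(diethoxyphosphoryl)-2-methylbut-2-enoate | CCOC(=O)/C(C)=C/CP(=O)(OCC)OCC | intermediate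
13 | (2E,4E,6E)-2,7-dimethylocta-2,4,6-trienedial | O=C/C(C)=C/C=C/C=C(C)/C=O | starting material
14 | ethyl (2E,4E,6E,8E,10E)-2,6,11-trimethyl-12-oxododeca-2,4,6,8,10-pentaenoate | CCOC(=O)/C(C)=C/C=C/C(C)=C/C=C/C=C(C)/C=O | intermediate
15 | ethyl (2E,4E,6E,8E,10E)-13-(1,3-dioxolan-2-yl)-2,6,11-trimethyltrideca-2,4,6,8,10,12-hexaenoate (12E/12Z) | CCOC(=O)/C(C)=C/C=C/C(C)=C/C=C/C=C(C)/C=CC1OCCO1 | intermediate
16 | ethyl (2E,4E,6E,8E,10E,12E)-2,6,11-trimethyl-14-oxotetradeca-2,4,6,8,10,12-hexaenoate | CCOC(=O)/C(C)=C/C=C/C(C)=C/C=C/C=C(C)/C=C/C=O | intermediate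
17 | 1,1-bis(4,4,5,5-tetramethyl-1,3,2-dioxaborolan-2-yl)ethane | CC(B1OC(C)(C)C(C)(C)O1)B1OC(C)(C)C(C)(C)O1 | starting material
18 | ethyl (2E,4E,6E,8E,10E,12E,14Z)-2,6,11-trimethyl-15-(4,4,5,5-tetramethyl-1,3,2-dioxaborolan-2-yl)hexadeca-2,4,6,8,10,12,14-heptaenoate | CCOC(=O)/C(C)=C/C=C/C(C)=C/C=C/C=C(C)/C=C/C=C(\C)B1OC(C)(C)C(C)(C)O1 | intermediate
19 | [(2Z,4E,6E,8E,10E,12E,14E)-16-ethoxy-6,11,15-trimethyl-16-oxohexadeca-2,4,6,8,10,12,14-heptaen-2-yl]boronic acid | CCOC(=O)/C(C)=C/C=C/C(C)=C/C=C/C=C(C)/C=C/C=C(\C)B(O)O | intermediate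
20 | ethyl (2E,4E,6E,8E,10E,12E,14Z)-15-(diethoxyboranyl)-2,6,11-trimethylhexadeca-2,4,6,8,10,12,14-heptaenoate | CCOC(=O)/C(C)=C/C=C/C(C)=C/C=C/C=C(C)/C=C/C=C(\C)B(OCC)OCC | intermediate
21 | ethyl (2E,4E,6E,8E,10E,12E,14E)-2,6,11-trimethyl-15-[(2R,6R,7aR)-4,4,7a-trimethyl-6-[(4-nitrobenzoyl)oxy]-2,4,5,6,7,7a-hexahydro-1-benzofuran-2-yl]hexadeca-2,4,6,8,10,12,14-heptaenoate | CCOC(=O)/C(C)=C/C=C/C(C)=C/C=C/C=C(C)/C=C/C=C(\C)[C@H]1C=C2C(C)(C)C[C@@H](OC(=O)c3ccc(cc3)[N+](=O)[O-])C[C@@]2(C)O1 | intermediate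
22 | (2R,6R,7aR)-2-[(2E,4E,6E,8E,10E,12E,14E)-16-hydroxy-6,11,15-trimethylhexadeca-2,4,6,8,10,12,14-heptaen-2-yl]-4,4,7a-trimethyl-2,4,5,6,7,7a-hexahydro-1-benzofuran-6-ol | OC/C(C)=C/C=C/C(C)=C/C=C/C=C(C)/C=C/C=C(\C)[C@H]1C=C2C(C)(C)C[C@@H](O)C[C@@]2(C)O1 | intermediate
23 | (2E,4E,6E,8E,10E,12E,14E)-15-[(2R,6R,7aR)-6-hydroxy-4,4,7a-trimethyl-2,4,5,6,7,7a-hexahydro-1-benzofuran-2-yl]-2,6,11-trimethylhexadeca-2,4,6,8,10,12,14-heptaenal | C\C(C=O)=C/C=C/C(C)=C/C=C/C=C(C)/C=C/C=C(\C)[C@H]1C=C2C(C)(C)C[C@@H](O)C[C@@]2(C)O1 | target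

**Step count**

Total: 15 steps. Longest linear sequence: 10 steps (steps 1–7, then 13, 14 and 15); the polyene branch is steps 8–12.

**Steps most likely to fail**

Step 13 (Proposed new method). The chiral borate may discriminate the two faces of a non-benzannulated furanylium ion poorly. Alkenyl transfer from an α-branched, acceptor-terminated polyenyl boronate may be slow, so that protodeboronation or an uncatalysed background reaction takes over. The product may also re-ionise at C2 and epimerise. The fallback uses known chemistry, sets out from 18 and 10 and comes back at 21. Boronate 18 is converted with aqueous KHF2 in methanol into the potassium trifluoroborate F1. F1 is coupled with acetal 10 under BF3·OEt2 in acetonitrile at −40 °C, the established alkenyltrifluoroborate–acetal substitution through the same furanylium ion. Without a chiral controller this should give 21 together with its C2 epimer F2, which are separated by chromatography. The unwanted epimer F2 is re-equilibrated with a trace of acid, the usual C8 epimerisation of furanoid 5,8-epoxides by reversible C–O heterolysis, and recycled.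

Step 7. Formation of the alkoxyphosphonium ion at the axial hydroxyl, which is flanked by two syn-axial methyl groups, may be slow, and anti-periplanar E2 elimination toward C5 or C7 may compete with substitution. The fallback sets out from 9 and comes back at 10. It replaces SN2 inversion by thermodynamic control: redox epimerisation of the carbinol with (η5-pentaphenylcyclopentadienyl)Ru(CO)2Cl and KOtBu in toluene should drain the strained axial alcohol into the equatorial 6R epimer F3. F3 is then acylated with 4-nitrobenzoyl chloride, Et3N and DMAP to give 10.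

Step 11. The α-boryl carbanion may add in a conjugate sense to the extended polyenal or attack the ester, and the syn-elimination may give incomplete control of the new trisubstituted double bond. The fallback sets out from 14 and comes back at 18, fixing that geometry by a syn-borylcupration instead.
- Aldehyde 14 is reduced (NaBH4, CeCl3, MeOH/THF, 0 °C) to the allylic alcohol F4, which is converted with PPh3·HBr into the phosphonium bromide F5.
- Separately, commercial ethyl but-2-ynoate undergoes copper-catalysed syn-addition of B2pin2/MeOH (CuCl, NaOtBu, Xantphos) to give ethyl (2Z)-3-(pinacolboryl)but-2-enoate F6, with boron trans to the ester.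
- F6 is reduced with DIBAL-H to the allylic alcohol F7 and oxidised with MnO2 to the boryl enal F8.
- Wittig reaction of the ylide from F5 (NaHMDS, THF, −78 °C → rt) with F8, followed by thermal equilibration of the new disubstituted double bond to E, gives 18.

**Further compounds**

F1 | step 13 | potassium trifluoro[(2Z,4E,6E,8E,10E,12E,14E)-16-ethoxy-6,11,15-trimethyl-16-oxohexadeca-2,4,6,8,10,12,14-heptaen-2-yl]borate | CCOC(=O)/C(C)=C/C=C/C(C)=C/C=C/C=C(C)/C=C/C=C(\C)[B-](F)(F)F.[K+]
F2 | step 13 | ethyl (2E,4E,6E,8E,10E,12E,14E)-2,6,11-trimethyl-15-[(2S,6R,7aR)-4,4,7a-trimethyl-6-[(4-nitrobenzoyl)oxy]-2,4,5,6,7,7a-hexahydro-1-benzofuran-2-yl]hexadeca-2,4,6,8,10,12,14-heptaenoate | CCOC(=O)/C(C)=C/C=C/C(C)=C/C=C/C=C(C)/C=C/C=C(\C)[C@@H]1C=C2C(C)(C)C[C@@H](OC(=O)c3ccc(cc3)[N+](=O)[O-])C[C@@]2(C)O1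
F3 | step 7 | (2RS,6R,7aR)-2-ethoxy-4,4,7a-trimethyl-2,4,5,6,7,7a-hexahydro-1-benzofuran-6-ol | CCOC1C=C2C(C)(C)C[C@@H](O)C[C@@]2(C)O1
F4 | step 11 | ethyl (2E,4E,6E,8E,10E)-12-hydroxy-2,6,11-trimethyldodeca-2,4,6,8,10-pentaenoate | CCOC(=O)/C(C)=C/C=C/C(C)=C/C=C/C=C(C)/CO
F5 | step 11 | [(2E,4E,6E,8E,10E)-12-ethoxy-2,7,11-trimethyl-12-oxododeca-2,4,6,8,10-pentaen-1-yl]triphenylphosphonium bromide | CCOC(=O)/C(C)=C/C=C/C(C)=C/C=C/C=C(C)/C[P+](c1ccccc1)(c1ccccc1)c1ccccc1.[Br-]
F6 | step 11 | ethyl (2Z)-3-(4,4,5,5-tetramethyl-1,3,2-dioxaborolan-2-yl)but-2-enoate | CCOC(=O)/C=C(\C)B1OC(C)(C)C(C)(C)O1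
F7 | step 11 | (2Z)-3-(4,4,5,5-tetramethyl-1,3,2-dioxaborolan-2-yl)but-2-en-1-ol | OC/C=C(\C)B1OC(C)(C)C(C)(C)O1
F8 | step 11 | (2Z)-3-(4,4,5,5-tetramethyl-1,3,2-dioxaborolan-2-yl)but-2-enal | O=C/C=C(\C)B1OC(C)(C)C(C)(C)O1
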